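**Retrosynthetic overview**

1. The target is a 7-methoxychromone (rings A and C) bonded through C3 to C1' of ring B; ring B carries 2'-OMe and a 2,2-dimethylpyran ring D fused at C3' (vinylic CH) and C4' (O). The last disconnection is C3–C1', a Suzuki–Miyaura coupling of a 3-iodochromone with the ring B/D boronate.
2. Ring D is cut at both of its bonds to ring B (C3'–CH= and C4'–O) and at O–CMe2. This gives an aryne with the triple bond between C3' and C4' plus 3-methylbut-2-enal, joined in one [2+2]/ring-opening/oxa-6π cascade.
3. Enabling feature: ring D sits on two adjacent ring B carbons, O on C4' and C on C3', and C3' is flanked by the methoxy-bearing C2'. A methoxy group beside an aryne triple bond sends a nucleophilic oxygen to the far carbon (C4') and the carbon partner to the near carbon (C3'), which is exactly the target pattern. A chlorine on C1' rides through as the coupling handle.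
4. The aryne precursor is the o-silylaryl triflate made from 4-chloro-3-methoxyphenol by carbamate-directed ortho-silylation between the two oxygens, then carbamate-to-triflate exchange.
5. Ring order: ring B is bought; ring D is formed in step 4; ring C is closed on ring A in step 7; the two halves are joined in step 8.

Key step: step 4

Remark: the target is achiral (no stereocenter, and the C3–C1' axis is not configurationally stable), so no stereocontrol is needed; transient and fallback compounds with one stereocenter are racemic.

**Route**

Step 1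
Reactants: 1 4-chloro-3-methoxyphenol
Product: 2 4-chloro-3-methoxyphenyl N-(propan-2-yl)carbamate
Conditions: i-PrNCO, Et3N (cat.), CH2Cl2, rt
Reagents that add atoms: isopropyl isocyanate, CC(C)N=C=O
Why: Base-catalysed addition of the phenol O–H across the isocyanate (carbamoylation) should give the secondary carbamate, which serves as ortho-directing group and as a phenol mask that mild base removes later.

Step 2
Reactants: 2 4-chloro-3-methoxyphenyl N-(propan-2-yl)carbamate
Product: 6 4-chloro-3-methoxy-2-(trimethylsilyl)phenyl N-(propan-2-yl)carbamate, via N-TBS carbamate 3 (not isolated), via aryllithium 4 (not isolated), via C-silylated N-TBS carbamate 5 (not isolated)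
Conditions: TBSOTf, TMEDA, Et2O, 0 °C to rt; then n-BuLi, TMEDA, −78 °C; then TMSCl, −78 °C to rt; aq. NaHSO4 work-up
Reagents that add atoms: chlorotrimethylsilane, C[Si](C)(C)Cl
Why: Directed ortho-metalation: after in-situ N-silylation, the carbamate and the methoxy group should cooperatively direct n-BuLi to the C–H between them (the aryl chloride does not exchange at −78 °C), TMSCl traps the aryllithium, and the acidic work-up cleaves the labile N–Si bond.

Step 3
Reactants: 6 4-chloro-3-methoxy-2-(trimethylsilyl)phenyl N-(propan-2-yl)carbamate
Product: 8 4-chloro-3-methoxy-2-(trimethylsilyl)phenyl trifluoromethanesulfonate, via silylphenol 7 (not isolated)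
Conditions: DBU, Et2NH, MeCN, 40 °C; then PhNTf2, rt
Reagents that add atoms: N-phenylbis(trifluoromethanesulfonimide), O=S(=O)(N(c1ccccc1)S(=O)(=O)C(F)(F)F)C(F)(F)F
Why: DBU deprotonates the carbamate N–H and E1cB loss of isopropyl isocyanate (scavenged by Et2NH as a urea) should unmask the phenoxide, which PhNTf2 sulfonylates in the same pot (one-pot carbamate cleavage/triflation of o-silylaryl carbamates).

Step 4
Reactants: 8 4-chloro-3-methoxy-2-(trimethylsilyl)phenyl trifluoromethanesulfonate; 9 3-methylbut-2-enal
Product: 13 6-chloro-5-methoxy-2,2-dimethyl-2H-chromene, via 4-chloro-3-methoxybenzyne 10 (not isolated), via benzoxete 11 (not isolated), via o-quinone methide 12 (not isolated)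
Conditions: CsF (3 equiv), 9 (4 equiv), MeCN, rt, slow addition of 8
Reagents that add atoms: none
Why: Fluoride attack on silicon and loss of triflate generate aryne 10; the carbonyl oxygen of 9 adds to the aryne carbon remote from OMe, the aryl anion formed next to OMe closes on the activated carbonyl carbon to give benzoxete 11 (formal [2+2], making the aryl–O and aryl–CH bonds), 4π-electrocyclic opening gives o-quinone methide 12, and oxa-6π-electrocyclisation makes the O–CMe2 bond. The closest known reaction type is the fluoride-induced annulation of arynes with α,β-unsaturated aldehydes to 2H-chromenes, an offshoot of aryne insertion into the C=O bond of aldehydes and formamides. Ring closures: the transient oxete by stepwise [2+2] (aryl anion onto the oxocarbenium carbon), then pyran ring D by thermal disrotatory 6π-electrocyclisation of the (Z)-1-oxatriene in 12, driven by re-aromatisation of ring B. No stereocenter is created, since C2 carries two methyl groups and the stereocenter of 11 is erased on ring opening. The selectivity needed is regiochemical, O on the carbon meta and C on the carbon ortho to OMe, and it is secured by the inductively withdrawing methoxy group beside the triple bond, which distorts the aryne so that the remote carbon is the more electrophilic one and the negative charge develops next to the oxygen-bearing carbon; the chlorine one position further on pulls in the same sense. Chemoselectivity for C=O over the C=C bond of 9 and over capture of 12 by a second aryne should be secured by excess 9, slow generation of 10 and the fast intramolecular 6π closure.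

Step 5
Reactants: 13 6-chloro-5-methoxy-2,2-dimethyl-2H-chromene
Product: 14 2-(5-methoxy-2,2-dimethyl-2H-chromen-6-yl)-4,4,5,5-tetramethyl-1,3,2-dioxaborolane
Conditions: B2pin2, Pd2(dba)3 (2 mol%), XPhos (8 mol%), KOAc, 1,4-dioxane, 100 °C
Reagents that add atoms: bis(pinacolato)diboron, CC1(C)OB(OC1(C)C)B1OC(C)(C)C(C)(C)O1
Why: Miyaura borylation of an aryl chloride: zerovalent palladium with the bulky, electron-rich biaryl phosphine should insert into the electron-rich, ortho-substituted C–Cl bond, and acetate-assisted transmetalation with B2pin2 gives the pinacol boronate while the chromene alkene stays untouched.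

Step 6
Reactants: 15 1-(2-hydroxy-4-methoxyphenyl)ethan-1-one (paeonol)
Product: 16 (E)-3-(dimethylamino)-1-(2-hydroxy-4-methoxyphenyl)prop-2-en-1-one
Conditions: DMF-DMA, toluene, 100 °C
Reagents that add atoms: N,N-dimethylformamide dimethyl acetal, COC(OC)N(C)C
Why: Condensation of the acetyl methyl group with the formamide acetal (enaminone formation) should give the push-pull (E)-enaminone, the hydrogen-bonded phenol staying free.

Step 7
Reactants: 16 (E)-3-(dimethylamino)-1-(2-hydroxy-4-methoxyphenyl)prop-2-en-1-one
Product: 17 3-iodo-7-methoxy-4H-chromen-4-one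
Conditions: I2, CHCl3, rt; aq. Na2S2O3 work-up
Reagents that add atoms: iodine, II
Why: Iodine-mediated cyclisation of an o-hydroxyaryl enaminone: electrophilic iodination at the enaminone α-carbon, attack of the phenol oxygen on the iminium carbon and loss of dimethylamine should close ring C as the 3-iodochromone.

Step 8
Reactants: 14 2-(5-methoxy-2,2-dimethyl-2H-chromen-6-yl)-4,4,5,5-tetramethyl-1,3,2-dioxaborolane; 17 3-iodo-7-methoxy-4H-chromen-4-one
Product: 18 7-methoxy-3-(5-methoxy-2,2-dimethyl-2H-chromen-6-yl)-4H-chromen-4-one (target)
Conditions: Pd(dppf)Cl2 (5 mol%), K2CO3, 1,4-dioxane/H2O, 80 °C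
Reagents that add atoms: none
Why: Suzuki–Miyaura coupling: the C–I bond of the 3-iodochromone adds readily to zerovalent palladium and the mild carbonate base should activate the boronate without opening the pyranone ring, forming the C3–C1' bond of the isoflavone.

**Compound list**

1 | 4-chloro-3-methoxyphenol | COc1cc(O)ccc1Cl | starting material
2 | 4-chloro-3-methoxyphenyl N-(propan-2-yl)carbamate | COc1cc(OC(=O)NC(C)C)ccc1Cl | intermediate
3 | 4-chloro-3-methoxyphenyl N-(tert-butyldimethylsilyl)-N-(propan-2-yl)carbamate (N-TBS carbamate) | COc1cc(OC(=O)N(C(C)C)[Si](C)(C)C(C)(C)C)ccc1Cl | intermediate (not isolated)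
4 | 2-lithio derivative of 3 (aryllithium) | COc1c([Li])c(OC(=O)N(C(C)C)[Si](C)(C)C(C)(C)C)ccc1Cl | intermediate (not isolated)
5 | 4-chloro-3-methoxy-2-(trimethylsilyl)phenyl N-(tert-butyldimethylsilyl)-N-(propan-2-yl)carbamate | COc1c([Si](C)(C)C)c(OC(=O)N(C(C)C)[Si](C)(C)C(C)(C)C)ccc1Cl | intermediate (not isolated)
6 | 4-chloro-3-methoxy-2-(trimethylsilyl)phenyl N-(propan-2-yl)carbamate | COc1c([Si](C)(C)C)c(OC(=O)NC(C)C)ccc1Cl | intermediate
7 | 4-chloro-3-methoxy-2-(trimethylsilyl)phenol (present as its DBU-H phenoxide) | COc1c([Si](C)(C)C)c(O)ccc1Cl | intermediate (not isolated)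
8 | 4-chloro-3-methoxy-2-(trimethylsilyl)phenyl trifluoromethanesulfonate | COc1c([Si](C)(C)C)c(OS(=O)(=O)C(F)(F)F)ccc1Cl | intermediate
9 | 3-methylbut-2-enal | CC(C)=CC=O | starting material
10 | 4-chloro-3-methoxybenzyne (1-chloro-2-methoxy-3,4-didehydrobenzene) | COC1=C(Cl)C=CC#C1 | intermediate (not isolated)
11 | 4-chloro-3-methoxy-2-(2-methylprop-1-en-1-yl)-2H-benzo[b]oxete (racemic) | COc1c(Cl)ccc2OC(C=C(C)C)c12 | intermediate (not isolated)
12 | (6Z)-4-chloro-5-methoxy-6-(3-methylbut-2-en-1-ylidene)cyclohexa-2,4-dien-1-one | O=C1C=CC(Cl)=C(OC)/C1=C/C=C(C)C | intermediate (not isolated)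
13 | 6-chloro-5-methoxy-2,2-dimethyl-2H-chromene | COc1c(Cl)ccc2OC(C)(C)C=Cc12 | intermediate
14 | 2-(5-methoxy-2,2-dimethyl-2H-chromen-6-yl)-4,4,5,5-tetramethyl-1,3,2-dioxaborolane | COc1c(B2OC(C)(C)C(C)(C)O2)ccc2OC(C)(C)C=Cc12 | intermediate
15 | 1-(2-hydroxy-4-methoxyphenyl)ethan-1-one (paeonol) | CC(=O)c1ccc(OC)cc1O | starting material
16 | (E)-3-(dimethylamino)-1-(2-hydroxy-4-methoxyphenyl)prop-2-en-1-one | COc1ccc(C(=O)/C=C/N(C)C)c(O)c1 | intermediate
17 | 3-iodo-7-methoxy-4H-chromen-4-one | COc1ccc2c(=O)c(I)coc2c1 | intermediate
18 | 7-methoxy-3-(5-methoxy-2,2-dimethyl-2H-chromen-6-yl)-4H-chromen-4-one | COc1ccc2c(=O)c(-c3ccc4c(c3OC)C=CC(C)(C)O4)coc2c1 | target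

**Step count and risks**

Total step count: 8. Longest linear sequence: 6 steps (steps 1, 2, 3, 4, 5, 8); steps 6 and 7 form the second branch.

Steps most likely to fail:

1. Step 4. The aryne may be lost to pathways other than carbonyl [2+2]: ene reaction with the allylic methyl groups of 9, fluoride-promoted self-condensation of the enal, or capture of the o-quinone methide by a second aryne before it electrocyclises. The fallback keeps the aryne but replaces the enal by a partner that cannot do this. It sets out from 8: aryne 10 (CsF, DMF, rt) inserts into the C=O bond of the solvent to give the racemic 4-chloro-3-methoxy-N,N-dimethyl-2H-benzo[b]oxet-2-amine F1 (not isolated), which aqueous work-up should hydrolyse to 3-chloro-6-hydroxy-2-methoxybenzaldehyde F2 with the same regiochemistry. 2-Methylprop-1-enylmagnesium bromide (2.5 equiv, THF, 0 °C) should then give the racemic diol 4-chloro-2-(1-hydroxy-3-methylbut-2-en-1-yl)-3-methoxyphenol F3. Warming F3 with PPTS in toluene dehydrates it to 12, which closes to 13, where the route is rejoined.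

2. Step 2. Metalation may occur at the other ortho position of the carbamate (para to OMe), because the chlorine turns the methoxy methyl toward the wanted C–H; anionic ortho-Fries migration or incomplete silylation of the crowded aryllithium is also possible. The fallback avoids the carbamate, the C–Si bond and the aryne. It sets out from 1: MOMCl/i-Pr2NEt (CH2Cl2) gives 1-chloro-2-methoxy-4-(methoxymethoxy)benzene F4. n-BuLi/TMEDA (THF, −78 to −40 °C) lithiates between the two ether oxygens, the classical doubly activated site, to give [3-chloro-2-methoxy-6-(methoxymethoxy)phenyl]lithium F5 (not isolated). This adds 1,2 to 9 to give racemic 1-[3-chloro-2-methoxy-6-(methoxymethoxy)phenyl]-3-methylbut-2-en-1-ol F6. HCl in MeOH (50 °C) removes the acetal and dehydrates the o-hydroxybenzyl allylic alcohol to 12, which electrocyclises to 13, where the route is rejoined.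

3. Step 8. Protodeboronation of the electron-rich ortho-methoxy boronate and base-induced opening of the pyranone ring of 17 may outrun a slow transmetalation. The fallback forms the C3–C1' bond by enolate arylation instead. It sets out from 13: Pd-catalysed α-arylation of purchased 7-methoxychroman-4-one F7 with chloride 13 (Pd2(dba)3, XPhos, K3PO4, toluene, 100 °C) should give the racemic isoflavanone 7-methoxy-3-(5-methoxy-2,2-dimethyl-2H-chromen-6-yl)chroman-4-one F8. Dehydrogenation with DDQ (1,4-dioxane, reflux) introduces the C2=C3 double bond and comes back to the route at 18.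

**Further compounds**

F1 | step 4 | 4-chloro-3-methoxy-N,N-dimethyl-2H-benzo[b]oxet-2-amine (racemic, not isolated) | COc1c(Cl)ccc2OC(N(C)C)c12
F2 | step 4 | 3-chloro-6-hydroxy-2-methoxybenzaldehyde | COc1c(Cl)ccc(O)c1C=O
F3 | step 4 | 4-chloro-2-(1-hydroxy-3-methylbut-2-en-1-yl)-3-methoxyphenol (racemic) | COc1c(Cl)ccc(O)c1C(O)C=C(C)C
F4 | step 2 | 1-chloro-2-methoxy-4-(methoxymethoxy)benzene | COCOc1ccc(Cl)c(OC)c1
F5 | step 2 | [3-chloro-2-methoxy-6-(methoxymethoxy)phenyl]lithium (not isolated) | COCOc1ccc(Cl)c(OC)c1[Li]
F6 | step 2 | 1-[3-chloro-2-methoxy-6-(methoxymethoxy)phenyl]-3-methylbut-2-en-1-ol (racemic) | COCOc1ccc(Cl)c(OC)c1C(O)C=C(C)C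
F7 | step 8 | 7-methoxychroman-4-one | COc1ccc2C(=O)CCOc2c1
F8 | step 8 | 7-methoxy-3-(5-methoxy-2,2-dimethyl-2H-chromen-6-yl)chroman-4-one (racemic) | COc1ccc2c(c1)OCC(c1ccc3OC(C)(C)C=Cc3c1OC)C2=O
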